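**Plan** (benzofuran numbering throughout)

- Cuts: the enal goes back to an isopropenyl group and this to a tertiary alcohol on C2; the benzylic acetate goes back to an aryl methyl ketone. The benzene ring is then cut at C3a–C7a, C4–C5 and C6–C7 into a 1,6-diyne (ethynyl ether on O1, ethynyl group on C3) and but-3-yn-2-one.
- Enabling feature: the benzene ring bears only O1 (at C7a), C3 (at C3a) and one carbon substituent at C5, para to O1. Its six carbons are therefore three alkynes, two already joined by the O1–C2–C3 unit that carries both ring stereocentres, and the para donor–acceptor pair (O1, acetyl) orients the third.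
- Forward order: open chain with C3 and C2 from prenal and trimethylsilylacetylene, then the ynol ether, then one rhodium-catalysed [2+2+2] event that closes the dihydrofuran and the benzene ring together. Dehydration, ketone reduction, acetylation and allylic oxidation finish the side chains.
- Stereochemistry: C3 from a catalytic asymmetric alkynylation of prenal; C2 from osmylation anti to the C3 oxygen (substrate control, gives the trans ring); the benzylic centre from asymmetric transfer hydrogenation (catalyst control).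
- C2 carries a 2-hydroxypropan-2-yl group until the ynol ether is consumed, because an allyl alkynyl ether would rearrange by a [3,3] shift to a ketene well below room temperature.

Key step: step 9

Assumption: induction in the zinc–ProPhenol alkynylation is ligand-controlled, and the ligand antipode that gives the R alcohol 3 is used; both antipodes are commercial.

**Route**

Step 1
Reactants: 1 3-methylbut-2-enal; 2 ethynyl(trimethyl)silane
Product: 3 (3R)-5-methyl-1-(trimethylsilyl)hex-4-en-1-yn-3-ol
Conditions: Me2Zn (3 equiv), ProPhenol ligand (10 mol %), Ph3PO (20 mol %), toluene, 0 °C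
Reagents that add atoms: none
Why: Catalytic asymmetric alkynylation of an aldehyde (ProPhenol–zinc alkynylation, established for α,β-unsaturated aldehydes): the alkynylzinc from 2 and Me2Zn adds 1,2 to the enal inside the chiral pocket formed by Me2Zn and the ligand, which selects one aldehyde face and sets C3 as R.

Step 2
Reactants: 3 (3R)-5-methyl-1-(trimethylsilyl)hex-4-en-1-yn-3-ol
Product: 4 tert-butyl(dimethyl){[(3R)-5-methyl-1-(trimethylsilyl)hex-4-en-1-yn-3-yl]oxy}silane
Conditions: t-BuMe2SiCl, imidazole, DMF, 0 °C to rt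
Reagents that add atoms: tert-butyl(chloro)dimethylsilane, CC(C)(C)[Si](C)(C)Cl
Why: Imidazole-promoted silyl ether formation masks the propargylic hydroxyl with a group that survives osmylation, the phosphorus reagents of step 6 and n-BuLi, and that later leaves with fluoride.

Step 3
Reactants: 4 tert-butyl(dimethyl){[(3R)-5-methyl-1-(trimethylsilyl)hex-4-en-1-yn-3-yl]oxy}silane
Product: 5 (3S,4S)-4-{[tert-butyl(dimethyl)silyl]oxy}-2-methyl-6-(trimethylsilyl)hex-5-yne-2,3-diol
Conditions: OsO4 (2 mol %), N-methylmorpholine N-oxide, acetone–H2O, 0 °C to rt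
Reagents that add atoms: osmium tetroxide, O=[Os](=O)(=O)=O; N-methylmorpholine N-oxide, C[N+]1([O-])CCOCC1; water, O
Why: Upjohn dihydroxylation: OsO4 adds to the trisubstituted alkene and not to the silylalkyne, and, with the allylic C–H eclipsing the double bond to avoid A(1,3) strain with the cis methyl group, it attacks anti to the allylic C–O bond (the empirical rule for osmylation of allylic ethers), which sets the new secondary carbinol as S and gives the 3,4-anti diol needed for the trans ring.

Step 4
Reactants: 5 (3S,4S)-4-{[tert-butyl(dimethyl)silyl]oxy}-2-methyl-6-(trimethylsilyl)hex-5-yne-2,3-diol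
Product: 6 (3S,4S)-4-{[tert-butyl(dimethyl)silyl]oxy}-2-hydroxy-2-methyl-6-(trimethylsilyl)hex-5-yn-3-yl formate
Conditions: acetic formic anhydride (1.3 equiv), pyridine, CH2Cl2, −20 to 0 °C
Reagents that add atoms: acetic formic anhydride, CC(=O)OC=O
Why: O-Formylation with a mixed anhydride acylates only the secondary hydroxyl under these conditions, so the oxygen that will become O1 is singled out from the tertiary one.

Step 5
Reactants: 6 (3S,4S)-4-{[tert-butyl(dimethyl)silyl]oxy}-2-hydroxy-2-methyl-6-(trimethylsilyl)hex-5-yn-3-yl formate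
Product: 7 (3S,4S)-4-{[tert-butyl(dimethyl)silyl]oxy}-2-methyl-2-[(triethylsilyl)oxy]-6-(trimethylsilyl)hex-5-yn-3-yl formate
Conditions: Et3SiOTf, 2,6-lutidine, CH2Cl2, −78 to 0 °C
Reagents that add atoms: triethylsilyl trifluoromethanesulfonate, CC[Si](CC)(CC)OS(=O)(=O)C(F)(F)F
Why: Silylation with a silyl triflate (the usual method for tertiary alcohols) blocks the tertiary hydroxyl, which the chlorophosphonium species of step 6 would otherwise chlorinate or eliminate.

Step 6
Reactants: 7 (3S,4S)-4-{[tert-butyl(dimethyl)silyl]oxy}-2-methyl-2-[(triethylsilyl)oxy]-6-(trimethylsilyl)hex-5-yn-3-yl formate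
Product: 8 (3S,4S)-4-{[tert-butyl(dimethyl)silyl]oxy}-3-[(2,2-dichloroethenyl)oxy]-2-methyl-2-[(triethylsilyl)oxy]-6-(trimethylsilyl)hex-5-yne
Conditions: PPh3 (4 equiv), CCl4 (10 equiv), THF, 60 °C
Reagents that add atoms: carbon tetrachloride, ClC(Cl)(Cl)Cl
Why: Wittig-type dichloromethylenation of a formate: PPh3 and CCl4 give Ph3P=CCl2, which olefinates the formyl C=O to the 2,2-dichloroethenyl ether, the standard precursor of an alkynyl ether, while silyl ethers and the silylalkyne are inert.

Step 7
Reactants: 8 (3S,4S)-4-{[tert-butyl(dimethyl)silyl]oxy}-3-[(2,2-dichloroethenyl)oxy]-2-methyl-2-[(triethylsilyl)oxy]-6-(trimethylsilyl)hex-5-yne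
Product: 10 (3S,4S)-4-(ethynyloxy)-5-methylhex-1-yne-3,5-diol, via silyl-protected ynol ether 9 (not isolated)
Conditions: n-BuLi (2.3 equiv), THF, −78 to −40 °C; MeOH; then Bu4NF, THF, 0 °C to rt; chromatography on Et3N-treated silica
Reagents that add atoms: none
Why: Double lithiation–elimination of a 2,2-dichloroethenyl ether (chlorine–lithium exchange, 1,2-shift of the Fritsch–Buttenberg–Wiechell type, deprotonation) gives the lithium alkynyl ether, methanol protonates it, and fluoride then cleaves both O–Si bonds and the C–SiMe3 bond while the base-stable ynol ether and both stereocentres stay untouched.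

Step 8
Reactants: 10 (3S,4S)-4-(ethynyloxy)-5-methylhex-1-yne-3,5-diol
Product: 11 (3S,4S)-4-(ethynyloxy)-5-hydroxy-5-methylhex-1-yn-3-yl 3-methylbutanoate
Conditions: (i-BuCO)2O (1.2 equiv), Et3N, DMAP (5 mol %), CH2Cl2, 0 °C
Reagents that add atoms: 3-methylbutanoic anhydride, CC(C)CC(=O)OC(=O)CC(C)C
Why: DMAP-catalysed acyl transfer (Steglich-type esterification with an anhydride) acylates the secondary propargylic hydroxyl and not the tertiary one, and the basic medium keeps the acid-sensitive ynol ether intact.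

Step 9
Reactants: 11 (3S,4S)-4-(ethynyloxy)-5-hydroxy-5-methylhex-1-yn-3-yl 3-methylbutanoate; 12 but-3-yn-2-one
Product: 13 (2S,3S)-5-acetyl-2-(2-hydroxypropan-2-yl)-2,3-dihydro-1-benzofuran-3-yl 3-methylbutanoate
Conditions: RhCl(PPh3)3 (5 mol %), 12 (3 equiv), toluene, 25–40 °C, 11 added slowly
Reagents that add atoms: none
Why: RhCl(PPh3)3 loses PPh3, binds both alkynes of 11 and couples them oxidatively to a rhodacyclopentadiene of trivalent rhodium (C3a–C7a bond); 12 then inserts into the Rh–C7 bond and reductive elimination joins C5 to C4, returning monovalent rhodium. The closest known reactions are the RhCl(PPh3)3-catalysed [2+2+2] cyclotrimerisations of N-ethynyl amide (ynamide) 1,6-diynes with monoalkynes and the rhodium-catalysed cyclotrimerisations of 1,6-diynes tethered through an aryl alkynyl ether oxygen. The dihydrofuran ring closes in the oxidative coupling (five-membered ring from a 1,6-diyne with the three-atom O1–C2–C3 tether), and the benzene ring closes by alkyne insertion and reductive elimination, formally a [2+2+2] cycloaddition. No stereocentre is formed, and C2 and C3 are spectators because no bond to them is made or broken. The step needs regioselective insertion of 12: C7 is the β-carbon of an enol ether and the most nucleophilic carbon of the metallacycle, the unsubstituted terminus of the ynone is its electrophilic carbon, so C7 should bond to it and the acetyl-bearing carbon should end at C5, para to O1, as in the pairing of a 2-alkoxydiene with an ynone. Cross-reaction over self-trimerisation of 12 is favoured by the intramolecular first coupling and the slow addition of 11, and the temperature stays at or below 40 °C because a secondary alkyl ynol ether loses ketene by a retro-ene path on heating.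

Step 10
Reactants: 13 (2S,3S)-5-acetyl-2-(2-hydroxypropan-2-yl)-2,3-dihydro-1-benzofuran-3-yl 3-methylbutanoate
Product: 14 (2R,3S)-5-acetyl-2-(prop-1-en-2-yl)-2,3-dihydro-1-benzofuran-3-yl 3-methylbutanoate
Conditions: MeO2CNSO2NEt3 (Burgess reagent, 2 equiv), toluene, 50 °C
Reagents that add atoms: none
Why: Burgess dehydration (syn elimination of the sulfamate ester) should take a hydrogen from one of the two methyl groups rather than the single C2–H flanked by two C–O bonds, and the para acetyl group lowers the donor power of O1 so that ionisation with ring expansion is not expected; the descriptor at C2 changes to R only through the CIP priorities.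

Step 11
Reactants: 14 (2R,3S)-5-acetyl-2-(prop-1-en-2-yl)-2,3-dihydro-1-benzofuran-3-yl 3-methylbutanoate
Product: 15 (2R,3S)-5-[(1S)-1-hydroxyethyl]-2-(prop-1-en-2-yl)-2,3-dihydro-1-benzofuran-3-yl 3-methylbutanoate
Conditions: RuCl[(S,S)-TsDPEN](p-cymene) (1 mol %), HCO2H–Et3N (5:2), EtOAc, 30 °C
Reagents that add atoms: none
Why: Noyori asymmetric transfer hydrogenation of an aryl methyl ketone: the ruthenium hydride of the (S,S)-TsDPEN catalyst delivers hydrogen through the usual six-membered outer-sphere transition state to give the S benzylic alcohol under catalyst control, while the esters and the isolated alkene are inert.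

Step 12
Reactants: 15 (2R,3S)-5-[(1S)-1-hydroxyethyl]-2-(prop-1-en-2-yl)-2,3-dihydro-1-benzofuran-3-yl 3-methylbutanoate
Product: 16 (2R,3S)-5-[(1S)-1-(acetyloxy)ethyl]-2-(prop-1-en-2-yl)-2,3-dihydro-1-benzofuran-3-yl 3-methylbutanoate
Conditions: Ac2O, pyridine, DMAP (cat.), CH2Cl2, 0 °C
Reagents that add atoms: acetic anhydride, CC(=O)OC(C)=O
Why: DMAP-catalysed acetylation of the secondary benzylic alcohol under basic conditions, which do not ionise the para-alkoxybenzylic centre, so its configuration is kept.

Step 13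
Reactants: 16 (2R,3S)-5-[(1S)-1-(acetyloxy)ethyl]-2-(prop-1-en-2-yl)-2,3-dihydro-1-benzofuran-3-yl 3-methylbutanoate
Product: 18 (2R,3S)-5-[(1S)-1-(acetyloxy)ethyl]-2-(3-oxoprop-1-en-2-yl)-2,3-dihydro-1-benzofuran-3-yl 3-methylbutanoate, via allylic alcohol 17 (not isolated)
Conditions: SeO2 (0.3 equiv), t-BuOOH (3 equiv), CH2Cl2, rt; then MnO2, CH2Cl2, rt
Reagents that add atoms: tert-butyl hydroperoxide, CC(C)(C)OO; selenium dioxide, O=[Se]=O
Why: Riley allylic oxidation in its catalytic t-BuOOH variant (ene reaction, then [2,3]-sigmatropic shift) should functionalise the methyl group of the 1,1-disubstituted alkene rather than the oxygen-bearing C2–H, and MnO2 then oxidises the primary allylic alcohol, the only free hydroxyl, to the enal.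

**Compound list**

1 | 3-methylbut-2-enal | CC(C)=CC=O | starting material
2 | ethynyl(trimethyl)silane | C#C[Si](C)(C)C | starting material
3 | (3R)-5-methyl-1-(trimethylsilyl)hex-4-en-1-yn-3-ol | CC(C)=C[C@H](C#C[Si](C)(C)C)O | intermediate
4 | tert-butyl(dimethyl){[(3R)-5-methyl-1-(trimethylsilyl)hex-4-en-1-yn-3-yl]oxy}silane | CC(C)=C[C@H](C#C[Si](C)(C)C)O[Si](C)(C)C(C)(C)C | intermediate
5 | (3S,4S)-4-{[tert-butyl(dimethyl)silyl]oxy}-2-methyl-6-(trimethylsilyl)hex-5-yne-2,3-diol | CC(C)(O)[C@@H](O)[C@H](C#C[Si](C)(C)C)O[Si](C)(C)C(C)(C)C | intermediate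
6 | (3S,4S)-4-{[tert-butyl(dimethyl)silyl]oxy}-2-hydroxy-2-methyl-6-(trimethylsilyl)hex-5-yn-3-yl formate | CC(C)(O)[C@@H](OC=O)[C@H](C#C[Si](C)(C)C)O[Si](C)(C)C(C)(C)C | intermediate
7 | (3S,4S)-4-{[tert-butyl(dimethyl)silyl]oxy}-2-methyl-2-[(triethylsilyl)oxy]-6-(trimethylsilyl)hex-5-yn-3-yl formate | CC(C)(O[Si](CC)(CC)CC)[C@@H](OC=O)[C@H](C#C[Si](C)(C)C)O[Si](C)(C)C(C)(C)C | intermediate
8 | (3S,4S)-4-{[tert-butyl(dimethyl)silyl]oxy}-3-[(2,2-dichloroethenyl)oxy]-2-methyl-2-[(triethylsilyl)oxy]-6-(trimethylsilyl)hex-5-yne | CC(C)(O[Si](CC)(CC)CC)[C@@H](OC=C(Cl)Cl)[C@H](C#C[Si](C)(C)C)O[Si](C)(C)C(C)(C)C | intermediate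
9 | (3S,4S)-4-{[tert-butyl(dimethyl)silyl]oxy}-3-(ethynyloxy)-2-methyl-2-[(triethylsilyl)oxy]-6-(trimethylsilyl)hex-5-yne | CC(C)(O[Si](CC)(CC)CC)[C@@H](OC#C)[C@H](C#C[Si](C)(C)C)O[Si](C)(C)C(C)(C)C | intermediate (not isolated)
10 | (3S,4S)-4-(ethynyloxy)-5-methylhex-1-yne-3,5-diol | CC(C)(O)[C@@H](OC#C)[C@H](C#C)O | intermediate
11 | (3S,4S)-4-(ethynyloxy)-5-hydroxy-5-methylhex-1-yn-3-yl 3-methylbutanoate | CC(C)(O)[C@@H](OC#C)[C@H](C#C)OC(=O)CC(C)C | intermediate
12 | but-3-yn-2-one | CC(=O)C#C | starting material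
13 | (2S,3S)-5-acetyl-2-(2-hydroxypropan-2-yl)-2,3-dihydro-1-benzofuran-3-yl 3-methylbutanoate | CC(C)(O)[C@H]1Oc2ccc(C(C)=O)cc2[C@@H]1OC(=O)CC(C)C | intermediate
14 | (2R,3S)-5-acetyl-2-(prop-1-en-2-yl)-2,3-dihydro-1-benzofuran-3-yl 3-methylbutanoate | C=C(C)[C@H]1Oc2ccc(C(C)=O)cc2[C@@H]1OC(=O)CC(C)C | intermediate
15 | (2R,3S)-5-[(1S)-1-hydroxyethyl]-2-(prop-1-en-2-yl)-2,3-dihydro-1-benzofuran-3-yl 3-methylbutanoate | C=C(C)[C@H]1Oc2ccc([C@H](C)O)cc2[C@@H]1OC(=O)CC(C)C | intermediate
16 | (2R,3S)-5-[(1S)-1-(acetyloxy)ethyl]-2-(prop-1-en-2-yl)-2,3-dihydro-1-benzofuran-3-yl 3-methylbutanoate | C=C(C)[C@H]1Oc2ccc([C@H](C)OC(C)=O)cc2[C@@H]1OC(=O)CC(C)C | intermediate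
17 | (2R,3S)-5-[(1S)-1-(acetyloxy)ethyl]-2-(3-hydroxyprop-1-en-2-yl)-2,3-dihydro-1-benzofuran-3-yl 3-methylbutanoate | C=C(CO)[C@H]1Oc2ccc([C@H](C)OC(C)=O)cc2[C@@H]1OC(=O)CC(C)C | intermediate (not isolated)
18 | (2R,3S)-5-[(1S)-1-(acetyloxy)ethyl]-2-(3-oxoprop-1-en-2-yl)-2,3-dihydro-1-benzofuran-3-yl 3-methylbutanoate | C=C(C=O)[C@H]1Oc2ccc([C@H](C)OC(C)=O)cc2[C@@H]1OC(=O)CC(C)C | target

**Totals**

Total step count: 13. Longest linear sequence: 13 steps (from 1).

**Steps most likely to fail**

1. Step 9. The ynone may insert into the rhodacycle in both orientations (acetyl at C6 as well as C5), or be drained by self-trimerisation and phosphine-initiated oligomerisation before the rhodacycle takes it up. Fallback, from 11 back to 13: the regiochemistry is moved from the insertion to the finished arene. Compound 11 is cyclotrimerised with acetylene (1 atm, RhCl(PPh3)3, toluene), which has no orientation, to give (2S,3S)-2-(2-hydroxypropan-2-yl)-2,3-dihydro-1-benzofuran-3-yl 3-methylbutanoate F1. Electrophilic bromination with N-bromosuccinimide in MeCN at 0 °C should go para to O1 and give (2S,3S)-5-bromo-2-(2-hydroxypropan-2-yl)-2,3-dihydro-1-benzofuran-3-yl 3-methylbutanoate F2. Stille coupling with tributyl(1-ethoxyvinyl)stannane (Pd(PPh3)4, toluene, 90 °C) should give (2S,3S)-5-(1-ethoxyethenyl)-2-(2-hydroxypropan-2-yl)-2,3-dihydro-1-benzofuran-3-yl 3-methylbutanoate F3, and brief treatment with dilute aqueous HCl in THF hydrolyses the enol ether to 13.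

2. Step 13. The ene reaction of SeO2 with the hindered 1,1-disubstituted alkene may stall, abstraction of the C2 hydrogen may open the dihydrofuran ring, and selenous acid may ionise the two benzylic esters. Fallback, from 16 back to 18: oxidation through an allylic chloride. N-Chlorosuccinimide with catalytic PhSeCl (ene-type chlorination with double-bond shift, CH2Cl2, rt) should give (2R,3S)-5-[(1S)-1-(acetyloxy)ethyl]-2-(3-chloroprop-1-en-2-yl)-2,3-dihydro-1-benzofuran-3-yl 3-methylbutanoate F4. N-Methylmorpholine N-oxide with NaI (cat.) in MeCN (Ganem oxidation) then converts the CH2Cl group into the aldehyde of 18.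

3. Step 3. Osmylation under pure substrate control may lose facial selectivity if the bulky silyl ether distorts the reactive conformer, giving a syn/anti diol mixture that is hard to separate. Fallback, from 3 back to 5: reagent-controlled epoxidation and hydrolysis. Sharpless asymmetric epoxidation of the free allylic alcohol 3 (Ti(OiPr)4, L-(+)-diisopropyl tartrate, t-BuOOH, CH2Cl2, −20 °C; matched pairing for the R carbinol, erythro-selective) should give (1S)-1-[(2S)-3,3-dimethyloxiran-2-yl]-3-(trimethylsilyl)prop-2-yn-1-ol F5. Acid-catalysed hydrolysis (HClO4 cat., THF–H2O, 0 °C) opens the epoxide at the tertiary carbon with the secondary C–O bond retained and gives (3S,4S)-2-methyl-6-(trimethylsilyl)hex-5-yne-2,3,4-triol F6. Selective silylation of the least hindered, propargylic hydroxyl (t-BuMe2SiCl, imidazole, DMF, −20 °C) gives 5.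

**Further compounds**

F1 | step 9 | (2S,3S)-2-(2-hydroxypropan-2-yl)-2,3-dihydro-1-benzofuran-3-yl 3-methylbutanoate | CC(C)(O)[C@H]1Oc2ccccc2[C@@H]1OC(=O)CC(C)C
F2 | step 9 | (2S,3S)-5-bromo-2-(2-hydroxypropan-2-yl)-2,3-dihydro-1-benzofuran-3-yl 3-methylbutanoate | CC(C)(O)[C@H]1Oc2ccc(Br)cc2[C@@H]1OC(=O)CC(C)C
F3 | step 9 | (2S,3S)-5-(1-ethoxyethenyl)-2-(2-hydroxypropan-2-yl)-2,3-dihydro-1-benzofuran-3-yl 3-methylbutanoate | CC(C)(O)[C@H]1Oc2ccc(C(=C)OCC)cc2[C@@H]1OC(=O)CC(C)C
F4 | step 13 | (2R,3S)-5-[(1S)-1-(acetyloxy)ethyl]-2-(3-chloroprop-1-en-2-yl)-2,3-dihydro-1-benzofuran-3-yl 3-methylbutanoate | C=C(CCl)[C@H]1Oc2ccc([C@H](C)OC(C)=O)cc2[C@@H]1OC(=O)CC(C)C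
F5 | step 3 | (1S)-1-[(2S)-3,3-dimethyloxiran-2-yl]-3-(trimethylsilyl)prop-2-yn-1-ol | CC1(C)O[C@H]1[C@H](C#C[Si](C)(C)C)O
F6 | step 3 | (3S,4S)-2-methyl-6-(trimethylsilyl)hex-5-yne-2,3,4-triol | CC(C)(O)[C@@H](O)[C@H](C#C[Si](C)(C)C)O
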